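The route rests on disconnecting the aryl C-3–O-3 bond of the dioxane ring. Until that ring is fused, ring A is symmetric about its C-1/C-4 axis, so in a 3,5-dibromo-4-alkoxy ring either bromide is an equivalent partner for the C-7' oxygen. One copper-catalysed intramolecular O-arylation thus closes the dioxane without a regiochemical question, carries the syn C-7'/C-8' pair unchanged into the trans ring and leaves the other bromide at C-5 as the latent phenol. The precursor is the syn (7'S,8'S) alcohol from an auxiliary-controlled glycolate aldol. Its C-1 carbon is kept as CH2OTIPS, since a carbonyl there lies para to O-4 and meta to both bromides and would only favour aryl migration.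

Key step: step 8

Numbering used: ring A runs from C-1 (carbon substituent) to C-6. O-3 and O-4 are the dioxane oxygens and C-5 is the site of the last phenol. C-7' (benzylic), C-8' and C-9' form the side chain of the syringyl unit. Ring B is the resorcinol ring.
Assumption: the boron enolate of the aryloxyacetyl imide is taken to have the same enolate geometry and facial sense as alkoxyacetyl and propionyl imides of the same auxiliary.

Step 1
Reactants: 1 methyl 3,5-dibromo-4-hydroxybenzoate; 2 tert-butyl bromoacetate
Product: 3 methyl 3,5-dibromo-4-(2-tert-butoxy-2-oxoethoxy)benzoate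
Conditions: K2CO3, DMF, 60 °C
Reagents that add atoms: none
Why: Williamson ether synthesis, in which K2CO3 fully ionises the acidic dibromophenol, the unhindered α-bromo ester is reactive enough for this weak hindered nucleophile, and using the ester form of the alkylating agent avoids a competing carboxylate nucleophile.

Step 2
Reactants: 3 methyl 3,5-dibromo-4-(2-tert-butoxy-2-oxoethoxy)benzoate
Product: 4 [2,6-dibromo-4-(methoxycarbonyl)phenoxy]acetic acid
Conditions: TFA, CH2Cl2, rt
Reagents that add atoms: none
Why: Acidolysis of the tert-butyl ester with loss of isobutene frees only the aliphatic acid, because the methyl benzoate and the aryl ether are inert to TFA.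

Step 3
Reactants: 4 [2,6-dibromo-4-(methoxycarbonyl)phenoxy]acetic acid; 5 (R)-4-benzyl-2-oxazolidinone
Product: 7 methyl 4-{2-[(4R)-4-benzyl-2-oxo-1,3-oxazolidin-3-yl]-2-oxoethoxy}-3,5-dibromobenzoate, via mixed pivalic anhydride 6 (not isolated)
Conditions: PivCl, Et3N, THF, −20 to 0 °C; then LiCl, 5, 0 °C to rt
Reagents that add atoms: pivaloyl chloride CC(C)(C)C(=O)Cl (its acyl group stays only in 6)
Why: N-acylation through a mixed anhydride, in which the lithium-activated oxazolidinone attacks the unhindered aryloxyacetyl carbonyl rather than the pivaloyl carbonyl and no strong base meets the methyl ester.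

Step 4
Reactants: 8 syringaldehyde
Product: 9 3,5-dimethoxy-4-(methoxymethoxy)benzaldehyde
Conditions: MOMCl, i-Pr2NEt, CH2Cl2, 0 °C to rt
Reagents that add atoms: chloromethyl methyl ether COCCl
Why: O-alkylation of the acidic para-formyl phenol to an acetal (MOM) ether, which tolerates boron triflate at low temperature, hydride, carbonate, fluoride and palladium and leaves only under acid at the end.

Step 5
Reactants: 7 methyl 4-{2-[(4R)-4-benzyl-2-oxo-1,3-oxazolidin-3-yl]-2-oxoethoxy}-3,5-dibromobenzoate; 9 3,5-dimethoxy-4-(methoxymethoxy)benzaldehyde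
Product: 12 syn aldol adduct methyl 4-({(1S,2R)-3-[(4R)-4-benzyl-2-oxo-1,3-oxazolidin-3-yl]-1-[3,5-dimethoxy-4-(methoxymethoxy)phenyl]-1-hydroxy-3-oxopropan-2-yl}oxy)-3,5-dibromobenzoate, via Z boron enolate 10 (not isolated), via boron aldolate 11 (not isolated)
Conditions: Bu2BOTf, Et3N, CH2Cl2, −78 to 0 °C; 9, −78 to 0 °C; then pH 7 buffer, MeOH, 30% H2O2, 0 °C
Reagents that add atoms: dibutylboron triflate CCCCB(CCCC)OS(=O)(=O)C(F)(F)F (its boron stays only in 10 and 11)
Why: Evans boron syn aldol, in which soft enolisation gives the Z enolate 10 and this adds to 9 through a chair Zimmerman–Traxler transition state on the face away from the benzyl group of the dipole-opposed (R)-auxiliary, setting C-8' and C-7' together (acyl 2R,3S, syn) in the sense that reads 7'S,8'S once C-9' is reduced.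

Step 6
Reactants: 12 syn aldol adduct
Product: 13 (1S,2S)-2-[2,6-dibromo-4-(hydroxymethyl)phenoxy]-1-[3,5-dimethoxy-4-(methoxymethoxy)phenyl]propane-1,3-diol
Conditions: LiBH4 (excess), MeOH, THF, 0 °C then 40 °C
Reagents that add atoms: none
Why: Hydride reduction with LiBH4, which takes the activated imide first at 0 °C (releasing the auxiliary before retro-aldol can intervene) and on warming reduces the methyl benzoate as well, so no chemoselectivity between the two carbonyls is asked for and the acceptor para to O-4 is gone before any hot base is used.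

Step 7
Reactants: 13 triol
Product: 14 (1S,2S)-2-{2,6-dibromo-4-[(triisopropylsilyloxy)methyl]phenoxy}-1-[3,5-dimethoxy-4-(methoxymethoxy)phenyl]-3-(triisopropylsilyloxy)propan-1-ol
Conditions: TIPSCl, imidazole, DMF, 0 °C to rt
Reagents that add atoms: triisopropylsilyl chloride CC(C)[Si](Cl)(C(C)C)C(C)C
Why: Silyl ether formation, in which bulky TIPSCl takes both primary alcohols and leaves the hindered secondary C-7' hydroxyl free, and TIPS is chosen because it resists base-induced O-9' to O-7' migration, which would expose a primary alkoxide able to close an isomeric six-membered ring.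

Step 8
Reactants: 14 syn alcohol (7'S,8'S)
Product: 15 (2S,3S)-5-bromo-2-[3,5-dimethoxy-4-(methoxymethoxy)phenyl]-3,7-bis[(triisopropylsilyloxy)methyl]-2,3-dihydro-1,4-benzodioxine (trans)
Conditions: CuI (15 mol %), 3,4,7,8-tetramethyl-1,10-phenanthroline (30 mol %), Cs2CO3, 4 Å molecular sieves, toluene (dilute), 100 °C, Ar
Reagents that add atoms: none
Why: Cs2CO3 hands the C-7' alkoxide to the phenanthroline-bound monovalent copper centre, this copper alkoxide cleaves one ortho C–Br bond of ring A by oxidative addition, and reductive elimination forms the C-3–O-3 aryl ether. The closest known reaction type is the ligand-accelerated Ullmann O-arylation of aliphatic alcohols with aryl bromides, which is established in its intramolecular form for 1,4-benzodioxanes and chromans. The dioxane closes as a six-membered ring in a formal 6-exo mode, the tethered oxygen reaching the ortho carbon through a seven-membered copper chelate. No stereocentre is formed and no bond at C-7' or C-8' is broken, so the syn 7'S,8'S pair appears unchanged as the trans diequatorial dioxane. Site selectivity is not required because rotation about C-4–O-4 exchanges the two bromides and either one gives 15, and a second coupling cannot follow because O-9' carries a TIPS group that does not migrate. The selectivity that is required is catalysis over the uncatalysed reactions of the alkoxide (ipso attack at C-4 with Smiles migration of ring A to O-7', or expulsion of the dibromophenoxide with epoxide formation), and it is secured by the non-accepting CH2OTIPS group para to O-4, by the syn configuration, which could only lead to a strained cis epoxide, and by toluene, which keeps the free alkoxide scarce.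

Step 9
Reactants: 15 trans bromo benzodioxane bis-TIPS ether
Product: 16 {(2S,3S)-5-bromo-2-[3,5-dimethoxy-4-(methoxymethoxy)phenyl]-2,3-dihydro-1,4-benzodioxine-3,7-diyl}dimethanol
Conditions: TBAF, THF, 0 °C to rt
Reagents that add atoms: none
Why: Fluoride-driven desilylation removes both TIPS groups, while the MOM acetal, the aryl bromide and the dioxane are inert to fluoride.

Step 10
Reactants: 16 diol
Product: 17 (2S,3S)-5-bromo-2-[3,5-dimethoxy-4-(methoxymethoxy)phenyl]-3-(hydroxymethyl)-2,3-dihydro-1,4-benzodioxine-7-carbaldehyde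
Conditions: MnO2 (excess), CH2Cl2, rt
Reagents that add atoms: none
Why: MnO2 oxidation is selective for the benzylic alcohol on ring A over the saturated primary C-9' alcohol, so the two hydroxyls need no differentiation by protecting groups.

Step 11
Reactants: 18 methyl 3,5-dihydroxybenzoate
Product: 19 methyl 3,5-bis(methoxymethoxy)benzoate
Conditions: MOMCl, i-Pr2NEt, CH2Cl2, 0 °C to rt
Reagents that add atoms: chloromethyl methyl ether COCCl
Why: Double O-alkylation to MOM acetals gives ring B the same acid-labile protection as the syringyl phenol, so one final operation can remove all of them.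

Step 12
Reactants: 19 methyl 3,5-bis(methoxymethoxy)benzoate
Product: 20 [3,5-bis(methoxymethoxy)phenyl]methanol
Conditions: LiAlH4, THF, 0 °C
Reagents that add atoms: none
Why: Standard LiAlH4 reduction of a benzoate ester to the benzylic alcohol, to which MOM ethers are inert.

Step 13
Reactants: 20 [3,5-bis(methoxymethoxy)phenyl]methanol
Product: 22 1-(bromomethyl)-3,5-bis(methoxymethoxy)benzene, via benzylic mesylate 21 (not isolated)
Conditions: MsCl, Et3N, CH2Cl2, 0 °C; then LiBr, THF, rt
Reagents that add atoms: lithium bromide [Li+].[Br-]; methanesulfonyl chloride CS(=O)(=O)Cl (its sulfonyl group stays only in 21)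
Why: Sulfonylation followed by SN2 halide displacement (Finkelstein type) gives the benzylic bromide under acid-free conditions that spare the MOM acetals.

Step 14
Reactants: 22 1-(bromomethyl)-3,5-bis(methoxymethoxy)benzene
Product: 23 diethyl [3,5-bis(methoxymethoxy)benzyl]phosphonate
Conditions: P(OEt)3, neat, 130 °C
Reagents that add atoms: triethyl phosphite CCOP(OCC)OCC
Why: Michaelis–Arbuzov reaction of a primary benzylic bromide, driven by loss of volatile bromoethane.

Step 15
Reactants: 23 diethyl [3,5-bis(methoxymethoxy)benzyl]phosphonate; 17 bromo aldehyde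
Product: 25 {(2S,3S)-5-bromo-7-[(E)-2-(3,5-bis(methoxymethoxy)phenyl)ethenyl]-2-[3,5-dimethoxy-4-(methoxymethoxy)phenyl]-2,3-dihydro-1,4-benzodioxin-3-yl}methanol, via potassium phosphonate anion 24 (not isolated)
Conditions: 23, KOtBu (excess), THF, 0 °C; then slow addition of 17, 0 °C to rt
Reagents that add atoms: potassium tert-butoxide CC(C)(C)[O-].[K+] (its potassium stays only in 24)
Why: Horner–Wadsworth–Emmons olefination of an aromatic aldehyde with a benzylic phosphonate should give the E stilbene through reversible addition and syn elimination from the less crowded adduct, the extra base covers the C-9' hydroxyl, and adding 17 to excess anion consumes the formyl acceptor para to O-4 before the C-9' alkoxide could attack C-4.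

Step 16
Reactants: 25 bromo stilbene
Product: 27 (2S,3S)-7-[(E)-2-(3,5-bis(methoxymethoxy)phenyl)ethenyl]-2-[3,5-dimethoxy-4-(methoxymethoxy)phenyl]-3-(hydroxymethyl)-2,3-dihydro-1,4-benzodioxin-5-ol, via pinacol boronate 26 (not isolated)
Conditions: Pd(dppf)Cl2 (5 mol %), B2pin2, KOAc, 1,4-dioxane, 90 °C; then NaBO3·4H2O, THF/H2O, rt
Reagents that add atoms: bis(pinacolato)diboron CC1(C)OB(OC1(C)C)B1OC(C)(C)C(C)(C)O1 (its boron stays only in 26); sodium perborate [Na+].[Na+].O[B-]1(O)OO[B-](O)(O)OO1
Why: Miyaura borylation (zerovalent palladium inserts into the surviving C-5–Br bond and acetate-assisted transmetalation delivers Bpin) followed by perborate oxidation with ipso boron-to-oxygen aryl shift places the phenol exactly where the bromide stood, the internal stilbene and the MOM groups are inert to both stages, and unveiling the phenol this late saves its protection.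

Step 17
Reactants: 27 tris-MOM phenol
Product: 28 target (2S,3S)-7-[(E)-2-(3,5-dihydroxyphenyl)ethenyl]-2-(4-hydroxy-3,5-dimethoxyphenyl)-3-(hydroxymethyl)-2,3-dihydro-1,4-benzodioxin-5-ol
Conditions: HCl (cat.), MeOH, 40 °C, Ar, dark
Reagents that add atoms: none
Why: Acid-catalysed acetal exchange with methanol removes the three aryl MOM groups under mild conditions, and any reversible ionisation at C-7' would re-close under control of the untouched C-8' centre to the more stable trans ring, so the configuration should be kept.

Compound list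
1 | methyl 3,5-dibromo-4-hydroxybenzoate | COC(=O)c1cc(Br)c(O)c(Br)c1 | starting material
2 | tert-butyl bromoacetate | CC(C)(C)OC(=O)CBr | starting material
3 | methyl 3,5-dibromo-4-(2-tert-butoxy-2-oxoethoxy)benzoate | COC(=O)c1cc(Br)c(OCC(=O)OC(C)(C)C)c(Br)c1 | intermediate
4 | [2,6-dibromo-4-(methoxycarbonyl)phenoxy]acetic acid | COC(=O)c1cc(Br)c(OCC(=O)O)c(Br)c1 | intermediate
5 | (R)-4-benzyl-2-oxazolidinone | O=C1N[C@H](Cc2ccccc2)CO1 | starting material
6 | mixed anhydride of 4 and pivalic acid | COC(=O)c1cc(Br)c(OCC(=O)OC(=O)C(C)(C)C)c(Br)c1 | intermediate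
7 | aryloxyacetyl imide of the (R)-auxiliary | COC(=O)c1cc(Br)c(OCC(=O)N2[C@H](Cc3ccccc3)COC2=O)c(Br)c1 | intermediate
8 | syringaldehyde | COc1cc(C=O)cc(OC)c1O | starting material
9 | 3,5-dimethoxy-4-(methoxymethoxy)benzaldehyde | COCOc1c(OC)cc(C=O)cc1OC | intermediate
10 | Z dibutylboron enolate of 7 | CCCCB(CCCC)O/C(=C\Oc1c(Br)cc(C(=O)OC)cc1Br)N1[C@H](Cc2ccccc2)COC1=O | intermediate
11 | dibutylboron aldolate of 12 | COc1cc([C@H](OB(CCCC)CCCC)[C@H](C(=O)N2[C@H](Cc3ccccc3)COC2=O)Oc2c(Br)cc(C(=O)OC)cc2Br)cc(OC)c1OCOC | intermediate
12 | syn aldol adduct (acyl 2R,3S; auxiliary 4R) | COc1cc([C@H](O)[C@H](C(=O)N2[C@H](Cc3ccccc3)COC2=O)Oc2c(Br)cc(C(=O)OC)cc2Br)cc(OC)c1OCOC | intermediate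
13 | (1S,2S) triol | COc1cc([C@H](O)[C@H](CO)Oc2c(Br)cc(CO)cc2Br)cc(OC)c1OCOC | intermediate
14 | (1S,2S) syn alcohol, bis-TIPS ether (key-step precursor) | COc1cc([C@H](O)[C@H](CO[Si](C(C)C)(C(C)C)C(C)C)Oc2c(Br)cc(CO[Si](C(C)C)(C(C)C)C(C)C)cc2Br)cc(OC)c1OCOC | intermediate
15 | (2S,3S) trans 5-bromo benzodioxane, bis-TIPS ether (key-step product) | COc1cc([C@@H]2Oc3cc(CO[Si](C(C)C)(C(C)C)C(C)C)cc(Br)c3O[C@H]2CO[Si](C(C)C)(C(C)C)C(C)C)cc(OC)c1OCOC | intermediate
16 | (2S,3S) bromo benzodioxane diol | COc1cc([C@@H]2Oc3cc(CO)cc(Br)c3O[C@H]2CO)cc(OC)c1OCOC | intermediate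
17 | (2S,3S) bromo benzodioxane hydroxy aldehyde | COc1cc([C@@H]2Oc3cc(C=O)cc(Br)c3O[C@H]2CO)cc(OC)c1OCOC | intermediate
18 | methyl 3,5-dihydroxybenzoate | COC(=O)c1cc(O)cc(O)c1 | starting material
19 | methyl 3,5-bis(methoxymethoxy)benzoate | COCOc1cc(OCOC)cc(C(=O)OC)c1 | intermediate
20 | [3,5-bis(methoxymethoxy)phenyl]methanol | COCOc1cc(CO)cc(OCOC)c1 | intermediate
21 | 3,5-bis(methoxymethoxy)benzyl methanesulfonate | COCOc1cc(COS(C)(=O)=O)cc(OCOC)c1 | intermediate
22 | 1-(bromomethyl)-3,5-bis(methoxymethoxy)benzene | COCOc1cc(CBr)cc(OCOC)c1 | intermediate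
23 | diethyl [3,5-bis(methoxymethoxy)benzyl]phosphonate | CCOP(=O)(Cc1cc(OCOC)cc(OCOC)c1)OCC | intermediate
24 | potassium salt of the carbanion of 23 | CCOP(=O)(OCC)[CH-]c1cc(OCOC)cc(OCOC)c1.[K+] | intermediate
25 | (2S,3S,E) bromo stilbene, tris-MOM | COc1cc([C@@H]2Oc3cc(/C=C/c4cc(OCOC)cc(OCOC)c4)cc(Br)c3O[C@H]2CO)cc(OC)c1OCOC | intermediate
26 | (2S,3S,E) C-5 pinacol boronate | COc1cc([C@@H]2Oc3cc(/C=C/c4cc(OCOC)cc(OCOC)c4)cc(B5OC(C)(C)C(C)(C)O5)c3O[C@H]2CO)cc(OC)c1OCOC | intermediate
27 | (2S,3S,E) C-5 phenol, tris-MOM | COc1cc([C@@H]2Oc3cc(/C=C/c4cc(OCOC)cc(OCOC)c4)cc(O)c3O[C@H]2CO)cc(OC)c1OCOC | intermediate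
28 | CNP0319597.1, (7'S,8'S), E | COc1cc([C@@H]2Oc3cc(/C=C/c4cc(O)cc(O)c4)cc(O)c3O[C@H]2CO)cc(OC)c1O | target

Total step count: 17. Longest linear sequence: 12 steps (1–3, 5–10, 15–17). Step 4 and steps 11–14 are side branches.

Steps most likely to fail

**Step 8.**
- What may go wrong: the hindered secondary alkoxide may bind copper too slowly. Ipso attack at C-4 with aryl migration, loss of the dibromophenoxide with epoxide formation, or hydrodebromination could then overtake the coupling.
- Fallback: the ring-closing bond is moved from C-3–O-3 to C-7'–O-3.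
- Setting out from 14, n-BuLi (2.1 equiv, THF, −78 °C) deprotonates the alcohol and exchanges a single bromide. A second exchange would require a trianion. B(OMe)3 traps the aryllithium as dimethyl arylboronate F1, and H2O2/NaOH in the same flask gives syn bromophenol F2.
- Catalytic camphorsulfonic acid with 4 Å molecular sieves in CH2Cl2 (0 °C to rt) then ionises the electron-rich benzylic alcohol, and the C-3 phenol captures the cation reversibly.
- C-8' is untouched and steers the closure to the diequatorial trans ring, so the path comes back to the route at 15.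

**Step 5.**
- What may go wrong: the bulky, weakly basic dibromoaryloxy group may slow enolisation or erode syn and facial selectivity. Retro-aldol loss of the electron-rich aldehyde may also occur during work-up.
- Fallback: the stereocentres are set by catalytic reduction instead of by the C–C bond formation.
- Setting out from 3 and 9, the lithium enolate of 3 (LiN(SiMe3)2, THF, −78 °C) adds to 9 without stereocontrol to give β-hydroxy ester F3. Dess–Martin periodinane oxidises it to the configurationally labile β-keto ester F4.
- Asymmetric transfer hydrogenation under dynamic kinetic resolution (RuCl[(R,R)-TsDPEN](p-cymene), HCO2H/Et3N, CH2Cl2, 30 °C) should fix C-7' by catalyst control and C-8' through the rapidly equilibrating keto ester, giving syn hydroxy ester F5.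
- Excess i-Bu2AlH (CH2Cl2, −78 °C to rt) reduces both esters, and the path comes back at triol 13.

**Step 17.**
- What may go wrong: once the syringyl phenol is free, acid may ionise the C-7'–O-3 bond, leading to solvolysis or epimerisation. The electron-rich stilbene may also oligomerise.
- Fallback: the acetals are exchanged for silyl ethers so that the last operation is a fluoride cleavage.
- Setting out from 27, TESOTf and 2,2'-bipyridyl (CH2Cl2, 0 °C to rt) convert the three aryl MOM groups into triethylsilyl ethers without Brønsted acid. They also silylate the two free hydroxyls, giving pentakis(triethylsilyl) ether F6.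
- Et3N·3HF in THF at 0 °C then frees all five hydroxyls close to neutrality, and the path comes back at target 28.

Further compounds
F1 | step 8 | dimethyl arylboronate, 14 with B(OMe)2 in place of one bromine (7'S,8'S) | COc1cc([C@H](O)[C@H](CO[Si](C(C)C)(C(C)C)C(C)C)Oc2c(Br)cc(CO[Si](C(C)C)(C(C)C)C(C)C)cc2B(OC)OC)cc(OC)c1OCOC
F2 | step 8 | syn bromophenol, 14 with OH in place of one bromine (7'S,8'S) | COc1cc([C@H](O)[C@H](CO[Si](C(C)C)(C(C)C)C(C)C)Oc2c(Br)cc(CO[Si](C(C)C)(C(C)C)C(C)C)cc2O)cc(OC)c1OCOC
F3 | step 5 | β-hydroxy ester, tert-butyl 2-aryloxy-3-aryl-3-hydroxypropanoate (mixture of stereoisomers) | COc1cc(C(O)C(C(=O)OC(C)(C)C)Oc2c(Br)cc(C(=O)OC)cc2Br)cc(OC)c1OCOC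
F4 | step 5 | β-keto ester, tert-butyl 2-aryloxy-3-aryl-3-oxopropanoate (racemic, C-8' labile) | COc1cc(C(=O)C(C(=O)OC(C)(C)C)Oc2c(Br)cc(C(=O)OC)cc2Br)cc(OC)c1OCOC
F5 | step 5 | syn hydroxy ester, tert-butyl (2R,3S)-2-aryloxy-3-aryl-3-hydroxypropanoate | COc1cc([C@H](O)[C@H](C(=O)OC(C)(C)C)Oc2c(Br)cc(C(=O)OC)cc2Br)cc(OC)c1OCOC
F6 | step 17 | pentakis(triethylsilyl) ether of 28 | COc1cc([C@@H]2Oc3cc(/C=C/c4cc(O[Si](CC)(CC)CC)cc(O[Si](CC)(CC)CC)c4)cc(O[Si](CC)(CC)CC)c3O[C@H]2CO[Si](CC)(CC)CC)cc(OC)c1O[Si](CC)(CC)CC
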